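Cuts: first the O–Si bond on ring B, then O1–C2 and C4–C4a of the pyran (ring C, from prenal), then C4a–C5 and C6–C7 of ring A. Behind these lie the acetylide–carbonyl bond of the ynone and the C8–CH2 prenyl bond, which is made on an acetoacetate.
Enabling feature: ring A (C4a, C5, C6, C7, C8, C8a) is a resorcinol with oxygen on C7 and C8a, prenyl on C8 between them, the acyl group on C6 ortho to the C7 hydroxyl, and hydrogen on C5. C7–C8–C8a–C4a is therefore the C1–C4 chain of methyl 2-prenylacetoacetate in bis-enol form, and C5–C6 is a terminal ynone that already carries the saturated chain and ring B.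
Forward: two three-step branches (the diene, and the ynone with ring B bought in as phloretic acid) meet in the benzannulation that builds ring A. Ring C is then closed on C4a, the only free carbon ortho to a ring oxygen, and desilylation ends the route.
Stereochemistry: the target has no stereocentre and no configurable double bond. The centres that appear in passing (α-carbon of the keto ester, hemiaminal carbon of the Grignard adduct, ketal carbon of the cycloadduct) are racemic and are erased.

Key step: step 7

Remark on the chemistry: chromene numbering (O1, C2, C3, C4, C4a, C5 to C8, C8a) is also applied to the ring A carbons of all precursors, and LiN(iPr)2 and ethynylmagnesium bromide are taken as the commercial solutions.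

Step 1
Reactants: 1 methyl acetoacetate; 2 prenyl bromide
Product: 3 methyl 2-acetyl-5-methylhex-4-enoate (methyl 2-prenylacetoacetate, racemic)
Conditions: 1 (1.3 equiv), K2CO3 (1.5 equiv), acetone, reflux
Reagents that add atoms: none
Why: Acetoacetic ester alkylation: the soft potassium enolate of 1 displaces bromide from the primary allylic carbon of 2 in an SN2 reaction at carbon, a small excess of 1 holds back dialkylation, and the new α-centre is racemic and is flattened in step 2.

Step 2
Reactants: 3 methyl 2-acetyl-5-methylhex-4-enoate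
Product: 4 methyl 5-methyl-2-[1-(trimethylsilyloxy)ethylidene]hex-4-enoate (expected as an E/Z mixture)
Conditions: TMSCl (1.6 equiv), Et3N (1.6 equiv), toluene, rt, 48–72 h; filtration under argon
Reagents that add atoms: chlorotrimethylsilane, C[Si](C)(C)Cl
Why: Silyl enol ether formation from the enol of a β-keto ester with TMSCl/Et3N, the usual first stage on the way to 1,3-bis(silyloxy)dienes and known to accept a 2-alkyl group, with a double-bond geometry that has no bearing on what follows.

Step 3
Reactants: 4 methyl 5-methyl-2-[1-(trimethylsilyloxy)ethylidene]hex-4-enoate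
Product: 6 1-methoxy-2-(3-methylbut-2-enyl)-1,3-bis(trimethylsilyloxy)buta-1,3-diene, via lithium dienolate 5 (not isolated)
Conditions: LiN(iPr)2 (1.3 equiv), THF, −78 °C; then TMSCl (1.5 equiv), −78 °C → rt; hexane, filtration under argon, used without chromatography
Reagents that add atoms: chlorotrimethylsilane, C[Si](C)(C)Cl
Why: Kinetic γ-deprotonation of the β-silyloxy enoate at its methyl group gives the extended ester dienolate 5, which the hard silyl chloride traps on oxygen (silyl ketene acetal formation), whereas the prenyl CH2 hangs on the α-carbon, gains no stabilisation from the ester and is left alone.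

Step 4
Reactants: 7 phloretic acid
Product: 8 3-(4-hydroxyphenyl)-N-methoxy-N-methylpropanamide
Conditions: MeNH(OMe)·HCl, EDC·HCl, HOBt (cat.), N-methylmorpholine, CH2Cl2–DMF, 0 °C → rt
Reagents that add atoms: N,O-dimethylhydroxylamine hydrochloride, CNOC.Cl
Why: Carbodiimide/HOBt amide coupling to the Weinreb amide, in which the amine outcompetes the phenol for the active ester so that ring B needs no protection yet.

Step 5
Reactants: 8 3-(4-hydroxyphenyl)-N-methoxy-N-methylpropanamide
Product: 9 3-[4-(tert-butyldimethylsilyloxy)phenyl]-N-methoxy-N-methylpropanamide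
Conditions: TBSCl, imidazole, DMF, rt
Reagents that add atoms: tert-butyldimethylsilyl chloride, CC(C)(C)[Si](C)(C)Cl
Why: Imidazole-promoted O-silylation of a phenol, which removes the only acidic proton that would quench the Grignard reagent of step 6 and the ketene acetal of step 7.

Step 6
Reactants: 9 3-[4-(tert-butyldimethylsilyloxy)phenyl]-N-methoxy-N-methylpropanamide; 10 ethynylmagnesium bromide
Product: 12 5-[4-(tert-butyldimethylsilyloxy)phenyl]pent-1-yn-3-one, via bromomagnesium hemiaminal chelate 11 (not isolated)
Conditions: 10 (0.5 M in THF, 2 equiv), THF, 0 °C → rt; inverse quench into ice-cold 1 M aq. HCl–Et2O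
Reagents that add atoms: none
Why: Weinreb ketone synthesis: the five-membered magnesium chelate 11 survives until the quench so that only one acetylide adds, and pouring into cold acid protonates the released N,O-dimethylhydroxylamine before it can add to the terminal ynone.

Step 7
Reactants: 6 1-methoxy-2-(3-methylbut-2-enyl)-1,3-bis(trimethylsilyloxy)buta-1,3-diene; 12 5-[4-(tert-butyldimethylsilyloxy)phenyl]pent-1-yn-3-one
Product: 15 1-[2,4-dihydroxy-3-(3-methylbut-2-enyl)phenyl]-3-[4-(tert-butyldimethylsilyloxy)phenyl]propan-1-one, via cyclohexa-1,4-diene cycloadduct 13 (not isolated), via bis(trimethylsilyl) ether 14 (not isolated)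
Conditions: 12 added slowly to 6 (1.6 equiv), toluene, 0 °C → rt, then 80 °C; then 10% aq. citric acid, THF–MeOH, rt
Reagents that add atoms: none
Why: This is a normal-electron-demand Diels-Alder benzannulation of a 1-alkoxy-1,3-bis(silyloxy)butadiene with an acetylenic ketone, the known route from such dienes and alkynyl ketones or esters to resorcinols. All three oxygen donors of 6 raise the HOMO coefficient at the CH2 terminus (future C4a), which bonds to the unsubstituted β-carbon of the ynone (future C5), while the ketene acetal carbon (future C7) bonds to the acyl-bearing carbon (future C6). Ring A closes as a six-membered all-carbon ring in a concerted but highly asynchronous [4+2] cycloaddition, and the stepwise alternative (Mukaiyama-Michael addition, then collapse of the allenolate onto the silyloxycarbenium carbon) would end at the same adduct 13. In 13 the methoxy group on C7 and a hydrogen on C4a sit 1,4 across the cyclohexadiene, so methanol leaves with gain of aromaticity to give 14, and citric acid then cleaves the two labile aryl trimethylsilyl ethers but not the aryl tert-butyldimethylsilyl ether. The only new centre (C7 of 13) is racemic and disappears on aromatisation, so no stereocontrol is needed. The selectivity required is regiochemical (C7 hydroxyl ortho and C8a hydroxyl para to the acyl group) and chemoselective (triple bond rather than C=O or the prenyl alkene), the first secured by the matched polarisation of the two partners and the second by working thermally, without Lewis acid, on the only electron-poor π bond.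

Step 8
Reactants: 15 1-[2,4-dihydroxy-3-(3-methylbut-2-enyl)phenyl]-3-[4-(tert-butyldimethylsilyloxy)phenyl]propan-1-one; 16 prenal (3-methylbut-2-enal)
Product: 18 1-[7-hydroxy-2,2-dimethyl-8-(3-methylbut-2-enyl)-2H-chromen-6-yl]-3-[4-(tert-butyldimethylsilyloxy)phenyl]propan-1-one, via ortho-quinone methide 17 (not isolated)
Conditions: 16 (2.5 equiv), ethylenediammonium diacetate (20 mol %), xylene, 140 °C
Reagents that add atoms: none
Why: Amine-salt-catalysed Knoevenagel-type condensation followed by oxa-6π electrocyclisation (the formal [3+3] chromene annulation of resorcinols with enals): the iminium ion of 16 is attacked by C4a, the only unsubstituted ring carbon ortho to an oxygen because C8 carries prenyl and C6 the acyl group, loss of water gives 17, and ring C closes between the C8a oxygen and the dimethyl-substituted terminus, so only the linear chromene can form.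

Step 9
Reactants: 18 1-[7-hydroxy-2,2-dimethyl-8-(3-methylbut-2-enyl)-2H-chromen-6-yl]-3-[4-(tert-butyldimethylsilyloxy)phenyl]propan-1-one
Product: 19 1-[7-hydroxy-2,2-dimethyl-8-(3-methylbut-2-enyl)-2H-chromen-6-yl]-3-(4-hydroxyphenyl)propan-1-one (CNP0163015.0)
Conditions: Bu4NF (1.1 equiv), AcOH (1.1 equiv), THF, 0 °C
Reagents that add atoms: none
Why: Fluoride-induced cleavage of an aryl silyl ether driven by the strong Si–F bond, buffered with acetic acid so that the phenoxide is protonated at once and the chromene, the prenyl group and the ketone are untouched.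

Compound list
1 | methyl acetoacetate | COC(=O)CC(C)=O | starting material
2 | prenyl bromide (1-bromo-3-methylbut-2-ene) | CC(C)=CCBr | starting material
3 | methyl 2-acetyl-5-methylhex-4-enoate (racemic) | COC(=O)C(CC=C(C)C)C(C)=O | intermediate
4 | methyl 5-methyl-2-[1-(trimethylsilyloxy)ethylidene]hex-4-enoate (geometry not fixed) | COC(=O)C(CC=C(C)C)=C(C)O[Si](C)(C)C | intermediate
5 | lithium 1-methoxy-2-(3-methylbut-2-enyl)-3-(trimethylsilyloxy)buta-1,3-dien-1-olate | C=C(O[Si](C)(C)C)C(CC=C(C)C)=C(OC)O[Li] | intermediate
6 | 1-methoxy-2-(3-methylbut-2-enyl)-1,3-bis(trimethylsilyloxy)buta-1,3-diene (ketene acetal geometry not fixed) | C=C(O[Si](C)(C)C)C(CC=C(C)C)=C(OC)O[Si](C)(C)C | intermediate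
7 | phloretic acid (3-(4-hydroxyphenyl)propanoic acid) | O=C(O)CCc1ccc(O)cc1 | starting material
8 | 3-(4-hydroxyphenyl)-N-methoxy-N-methylpropanamide | CON(C)C(=O)CCc1ccc(O)cc1 | intermediate
9 | 3-[4-(tert-butyldimethylsilyloxy)phenyl]-N-methoxy-N-methylpropanamide | CON(C)C(=O)CCc1ccc(O[Si](C)(C)C(C)(C)C)cc1 | intermediate
10 | ethynylmagnesium bromide | C#C[Mg]Br | starting material
11 | bromomagnesium salt of 5-[4-(tert-butyldimethylsilyloxy)phenyl]-3-[methoxy(methyl)amino]pent-1-yn-3-ol (racemic chelate) | C#CC(CCc1ccc(O[Si](C)(C)C(C)(C)C)cc1)(O[Mg]Br)N(C)OC | intermediate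
12 | 5-[4-(tert-butyldimethylsilyloxy)phenyl]pent-1-yn-3-one | C#CC(=O)CCc1ccc(O[Si](C)(C)C(C)(C)C)cc1 | intermediate
13 | 1-[6-methoxy-5-(3-methylbut-2-enyl)-4,6-bis(trimethylsilyloxy)cyclohexa-1,4-dien-1-yl]-3-[4-(tert-butyldimethylsilyloxy)phenyl]propan-1-one (racemic) | COC1(O[Si](C)(C)C)C(CC=C(C)C)=C(O[Si](C)(C)C)CC=C1C(=O)CCc1ccc(O[Si](C)(C)C(C)(C)C)cc1 | intermediate
14 | 1-[3-(3-methylbut-2-enyl)-2,4-bis(trimethylsilyloxy)phenyl]-3-[4-(tert-butyldimethylsilyloxy)phenyl]propan-1-one | CC(C)=CCc1c(O[Si](C)(C)C)ccc(C(=O)CCc2ccc(O[Si](C)(C)C(C)(C)C)cc2)c1O[Si](C)(C)C | intermediate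
15 | 1-[2,4-dihydroxy-3-(3-methylbut-2-enyl)phenyl]-3-[4-(tert-butyldimethylsilyloxy)phenyl]propan-1-one | CC(C)=CCc1c(O)ccc(C(=O)CCc2ccc(O[Si](C)(C)C(C)(C)C)cc2)c1O | intermediate
16 | prenal (3-methylbut-2-enal) | CC(C)=CC=O | starting material
17 | 4-{3-[4-(tert-butyldimethylsilyloxy)phenyl]propanoyl}-3-hydroxy-2-(3-methylbut-2-enyl)-6-(3-methylbut-2-enylidene)cyclohexa-2,4-dien-1-one (exocyclic geometry not fixed) | CC(C)=CCC1=C(O)C(C(=O)CCc2ccc(O[Si](C)(C)C(C)(C)C)cc2)=CC(=CC=C(C)C)C1=O | intermediate
18 | 1-[7-hydroxy-2,2-dimethyl-8-(3-methylbut-2-enyl)-2H-chromen-6-yl]-3-[4-(tert-butyldimethylsilyloxy)phenyl]propan-1-one | CC(C)=CCc1c(O)c(C(=O)CCc2ccc(O[Si](C)(C)C(C)(C)C)cc2)cc2c1OC(C)(C)C=C2 | intermediate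
19 | 1-[7-hydroxy-2,2-dimethyl-8-(3-methylbut-2-enyl)-2H-chromen-6-yl]-3-(4-hydroxyphenyl)propan-1-one | CC(C)=CCc1c(O)c(C(=O)CCc2ccc(O)cc2)cc2c1OC(C)(C)C=C2 | target

Total step count: 9. Longest linear sequence: 6 steps (1, 2, 3, 7, 8, 9 from methyl acetoacetate, or 4, 5, 6, 7, 8, 9 from phloretic acid).

Steps most likely to fail

Step 7. The addition may stop after the first C–C bond, giving conjugate addition without ring closure. The crowded ketene acetal terminus may also react so slowly that the ynone oligomerises or the diene is hydrolysed. On aromatisation, silanol may leave in place of methanol. The fallback buys ring A instead of building it; it sets out from amide 9 and bromide 2 and comes back at 19. Resorcinol is protected with chloromethyl methyl ether and iPr2NEt as 1,3-bis(methoxymethoxy)benzene F1. Directed ortho-lithiation between the two acetal oxygens (n-BuLi, THF, 0 °C) and alkylation with 2 give 1,3-bis(methoxymethoxy)-2-(3-methylbut-2-enyl)benzene F2. A second directed lithiation next to one acetal oxygen (n-BuLi, TMEDA) and acylation by 9 give 1-[2,4-bis(methoxymethoxy)-3-(3-methylbut-2-enyl)phenyl]-3-[4-(tert-butyldimethylsilyloxy)phenyl]propan-1-one F3. Brief treatment with methanolic HCl removes both acetals and the silyl ether to give 1-[2,4-dihydroxy-3-(3-methylbut-2-enyl)phenyl]-3-(4-hydroxyphenyl)propan-1-one F4. The condensation with 16 under the conditions of step 8, to which the isolated phenol of ring B is inert, then leads directly to 19.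

Step 8. Attack by C4a may be sluggish because the acyl group lowers the nucleophilicity of the resorcinol. Self-condensation of the enal or aldol chemistry at the ketone α-CH2 could then take over. The fallback replaces the condensation by a sigmatropic route; it sets out from 15 and comes back at 18. The C8a hydroxyl is etherified with 3-chloro-3-methylbut-1-yne (DBU, CuCl2·2H2O cat., MeCN, 0 °C), while the C7 hydroxyl stays tied up in its hydrogen bond to the ketone. This gives 1-[2-hydroxy-3-(3-methylbut-2-enyl)-4-(2-methylbut-3-yn-2-yloxy)phenyl]-3-[4-(tert-butyldimethylsilyloxy)phenyl]propan-1-one F5. Heating in N,N-diethylaniline should then set off an aromatic propargyl Claisen rearrangement to C4a, enolisation, a 1,5-hydrogen shift and oxa-6π closure to 18.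

Step 6. The amine released on collapse of the chelate may add to the terminal ynone during the quench, or the basic medium may oligomerise the ynone. The fallback passes through the alcohol oxidation level; it sets out from 9 and comes back at 12. Reduction with iBu2AlH (THF, −78 °C) gives 3-[4-(tert-butyldimethylsilyloxy)phenyl]propanal F6. Addition of 10 gives racemic 5-[4-(tert-butyldimethylsilyloxy)phenyl]pent-1-yn-3-ol F7. Dess-Martin periodinane (CH2Cl2, rt) then oxidises it to 12 in an amine-free, non-basic medium.

Further compounds
F1 | step 7 | 1,3-bis(methoxymethoxy)benzene | COCOc1cccc(OCOC)c1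
F2 | step 7 | 1,3-bis(methoxymethoxy)-2-(3-methylbut-2-enyl)benzene | COCOc1cccc(OCOC)c1CC=C(C)C
F3 | step 7 | 1-[2,4-bis(methoxymethoxy)-3-(3-methylbut-2-enyl)phenyl]-3-[4-(tert-butyldimethylsilyloxy)phenyl]propan-1-one | COCOc1ccc(C(=O)CCc2ccc(O[Si](C)(C)C(C)(C)C)cc2)c(OCOC)c1CC=C(C)C
F4 | step 7 | 1-[2,4-dihydroxy-3-(3-methylbut-2-enyl)phenyl]-3-(4-hydroxyphenyl)propan-1-one | CC(C)=CCc1c(O)ccc(C(=O)CCc2ccc(O)cc2)c1O
F5 | step 8 | 1-[2-hydroxy-3-(3-methylbut-2-enyl)-4-(2-methylbut-3-yn-2-yloxy)phenyl]-3-[4-(tert-butyldimethylsilyloxy)phenyl]propan-1-one | C#CC(C)(C)Oc1ccc(C(=O)CCc2ccc(O[Si](C)(C)C(C)(C)C)cc2)c(O)c1CC=C(C)C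
F6 | step 6 | 3-[4-(tert-butyldimethylsilyloxy)phenyl]propanal | O=CCCc1ccc(O[Si](C)(C)C(C)(C)C)cc1
F7 | step 6 | 5-[4-(tert-butyldimethylsilyloxy)phenyl]pent-1-yn-3-ol (racemic) | C#CC(O)CCc1ccc(O[Si](C)(C)C(C)(C)C)cc1
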